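The route reads each α-methyl group of the two C8/C8′ 2-methylbutanoyl side chains on the chroman benzene rings as the former CH2 of a silyloxycyclopropane. That cyclopropane spans the carbonyl carbon and the α-carbon of a plain butanoyl chain. One double, ligand-controlled Simmons–Smith methylene transfer forms both three-membered rings, four C–C bonds and both α-stereocentres. Acid then spends the ring strain by breaking only the CH2–C(O) bonds. The precursor is the bis[(Z)-trimethylsilyl enol ether] of the tetra-MOM-protected, C6–C6′ 6-methylheptylidene-bridged bis(8-butanoyl-2,2-dimethylchroman). It is made by dimerising one regiodefined monomer whose only free aromatic carbon is C6.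

Key step: step 9

Assumption: the face that N-Boc-Val-Pro-OMe selects on so twisted an aryl enol ether cannot be derived with certainty, so the route is written for whichever of the equally accessible D,D- and L,L-ligands (one peptide coupling from Boc-Val-OH and Pro-OMe) delivers the drawn enantiomer, and a model run on the monomeric enol ether settles the sense.

Stereochemical bookkeeping: the (Z)-enol ether has ethyl cis to silyloxy. Syn addition gives the (1R,2S)-cyclopropane, where C1 is the carbinol carbon and C2 the ethyl-bearing carbon. Cleavage of CH2–C1 leaves C2 untouched, and it is then named (R) only because the CIP ranking of its substituents changes. The bridging carbon bears two identical arms and is not a stereocentre.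

Step 1
Reactants: 1 phloroglucinol; 2 butanoic acid
Product: 3 1-(2,4,6-trihydroxyphenyl)butan-1-one
Conditions: BF3·OEt2 (promoter and solvent), 85 °C; aq. NaOAc work-up
Reagents that add atoms: none
Why: Friedel–Crafts (Nencki-type) C-acylation of a very electron-rich arene, which should stop after one acyl group because the ketone, held as its boron chelate, deactivates the ring.

Step 2
Reactants: 3 1-(2,4,6-trihydroxyphenyl)butan-1-one
Product: 4 1-[2,4-bis(benzyloxy)-6-hydroxyphenyl]butan-1-one
Conditions: BnBr (2.05 equiv), K2CO3 (2.2 equiv), DMF, rt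
Reagents that add atoms: benzyl bromide, BrCc1ccccc1
Why: Williamson etherification takes the para hydroxyl and one ortho hydroxyl, while the last ortho hydroxyl is held back by its hydrogen bond to the ketone and is thereby singled out as the future ring oxygen O1.

Step 3
Reactants: 4 1-[2,4-bis(benzyloxy)-6-hydroxyphenyl]butan-1-one; 5 3-chloro-3-methylbut-1-yne
Product: 6 1-{2,4-bis(benzyloxy)-6-[(2-methylbut-3-yn-2-yl)oxy]phenyl}butan-1-one
Conditions: K2CO3, KI, CuI (5 mol %), DMF, 60 °C, argon
Reagents that add atoms: none
Why: Copper-assisted O-propargylation of a phenoxide with a tertiary propargylic chloride (ionisation-type substitution), the standard entry to aryl 1,1-dimethylpropargyl ethers, with only one free O–H available.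

Step 4
Reactants: 6 1-{2,4-bis(benzyloxy)-6-[(2-methylbut-3-yn-2-yl)oxy]phenyl}butan-1-one
Product: 8 1-[5,7-bis(benzyloxy)-2,2-dimethyl-2H-chromen-8-yl]butan-1-one, via ortho-allenylphenol 7 (not isolated)
Conditions: o-xylene, 140 °C
Reagents that add atoms: none
Why: Aromatic propargyl Claisen rearrangement to the only free ortho carbon, then tautomerisation to 7, a 1,5-hydrogen shift and oxa-6π electrocyclisation, so the pyran oxygen necessarily ends up next to the acyl-bearing carbon, which becomes C8.

Step 5
Reactants: 8 1-[5,7-bis(benzyloxy)-2,2-dimethyl-2H-chromen-8-yl]butan-1-one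
Product: 9 1-(5,7-dihydroxy-2,2-dimethylchroman-8-yl)butan-1-one
Conditions: H2 (1 atm), Pd/C, EtOAc–MeOH, rt
Reagents that add atoms: none
Why: Heterogeneous catalytic hydrogenation saturates the C3–C4 alkene and hydrogenolyses both benzyl ethers in one operation, while the hindered, hydrogen-bonded aryl ketone should stay untouched under neutral conditions.

Step 6
Reactants: 9 1-(5,7-dihydroxy-2,2-dimethylchroman-8-yl)butan-1-one (2 equiv); 10 6-methylheptanal
Product: 12 1,1′-[(6-methylheptane-1,1-diyl)bis(5,7-dihydroxy-2,2-dimethylchromane-6,8-diyl)]bis(butan-1-one), via benzylic carbinol 11 (not isolated)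
Conditions: p-TsOH·H2O (10 mol %), 4 Å MS, CH2Cl2, 0 °C → rt
Reagents that add atoms: none
Why: Baeyer-type phenol–aldehyde condensation (hydroxyalkylation to 11, ionisation to an ortho-quinone methide, Friedel–Crafts capture by a second molecule of 9), which can neither oligomerise nor give regioisomers because C6, activated by O5, O7 and O1, is the only aromatic C–H.

Step 7
Reactants: 12 bridged tetraphenol bis(butanoyl) compound
Product: 13 1,1′-{(6-methylheptane-1,1-diyl)bis[5,7-bis(methoxymethoxy)-2,2-dimethylchromane-6,8-diyl]}bis(butan-1-one)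
Conditions: NaH (4.4 equiv), MOMCl (6 equiv), DMF, 0 °C → rt
Reagents that add atoms: chloromethyl methyl ether, COCCl
Why: Williamson-type O-alkylation of the four sodium phenoxides with a small, hard electrophile should reach even the chelated, flanked O7 positions, and it removes every O–H that would later consume the amide base or the zinc carbenoid.

Step 8
Reactants: 13 tetrakis(MOM) bis(butanoyl) compound
Product: 15 6,6′-(6-methylheptane-1,1-diyl)bis{5,7-bis(methoxymethoxy)-2,2-dimethyl-8-[(Z)-1-(trimethylsilyloxy)but-1-enyl]chromane}, via bis-lithium (Z)-enolate 14 (not isolated)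
Conditions: LiN(SiMe3)2 (3 equiv), THF–DMPU 4:1, −78 °C; Me3SiCl–Et3N, −78 → 0 °C; cold NaHCO3 work-up, Et3N-deactivated silica
Reagents that add atoms: chlorotrimethylsilane, C[Si](C)(C)Cl
Why: Amide-base enolisation and O-silylation, in which LiN(i-Pr)2 is avoided because an arene twisted by two ortho oxygens looks small in the closed chair-like deprotonation transition state and would favour the (E)-enolate, whereas the weaker hexamethyldisilazide in a lithium-solvating medium reacts through an open, product-like transition state that places ethyl away from the arene and cis to oxygen, as known for mesityl-type ethyl ketones.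

Step 9
Reactants: 15 bis[(Z)-trimethylsilyl enol ether]; 16 diiodomethane
Product: 17 6,6′-(6-methylheptane-1,1-diyl)bis{8-[(1R,2S)-2-ethyl-1-(trimethylsilyloxy)cyclopropyl]-5,7-bis(methoxymethoxy)-2,2-dimethylchromane}
Conditions: N-Boc-Val-Pro-OMe (3 equiv; D,D or L,L, the enantiomer that gives the required 1R,2S configuration), Zn(C2H5)2 (3 equiv), CH2Cl2, 0 °C; CH2I2 (3 equiv), −40 °C; then 15, −40 → −20 °C; Et3N then aq. NaHCO3 quench
Reagents that add atoms: diiodomethane (16, the CH2 donor, also listed as reactant), ICI
Why: Proposed new method: the carbamate-N-zincated dipeptide carries an ICH2–Zn unit that hands its CH2 to each electron-rich C=C through the concerted, stereospecific butterfly [2+1] transition state of the Simmons–Smith reaction; the closest known reaction type is the dipeptide-mediated asymmetric cyclopropanation of (Z)-1-aryl-1-silyloxyalkenes, which has not been shown for arenes with two ortho oxygen substituents or for two alkenes in one substrate. Each cyclopropane closes by intermolecular syn addition of the one-carbon unit to both alkene carbons at once (C2–CH2 and C1–CH2 bonds formed together), so no ring-size or regiochemical choice arises. Syn addition turns the (Z) geometry into the cis relation of ethyl and silyloxy groups and thereby couples C1 (R) to C2 (S), while the absolute face, and with it C2 (the future α-carbon), is chosen by the ligand alone. The substrate adds no bias of its own, because the arene stands perpendicular to the alkene and rotation about the C8–C1 bond exchanges the O7-MOM and O1 flanks of the two faces. The step needs chemoselectivity and suppression of unligated carbenoid: the enol ethers are the only alkenes, all O–H groups are capped, and a full equivalent of ligand per alkene is used because the MOM oxygens could otherwise recruit free Zn(CH2I)2. As the two sites react independently, a wrong-face event ends in a separable (R,S)-type diastereomer, so the enantiopurity of 17 should be statistically amplified.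

Step 10
Reactants: 17 bis(silyloxycyclopropane)
Product: 20 (2R,2′R)-1,1′-[(6-methylheptane-1,1-diyl)bis(5,7-dihydroxy-2,2-dimethylchromane-6,8-diyl)]bis(2-methylbutan-1-one), via bis-cyclopropanol 18 (not isolated), via MOM-protected bis-ketone 19 (not isolated)
Conditions: HCl (0.1 M) in MeOH–THF, 0 °C; then HCl raised to 1.5 M, rt
Reagents that add atoms: none
Why: Acid methanolysis removes the silyl groups, the cyclopropanols 18 open by electrophilic (SE2) protonation at the unsubstituted, least hindered ring carbon with push from the hydroxyl oxygen (the acid variant of the siloxycyclopropane route to α-methyl ketones) so that only CH2–C1 breaks and no bond at the α-carbon is touched, and the same medium then transacetalises the four MOM ethers, acid being preferred to base because acid-catalysed enolisation of a hindered sec-alkyl aryl ketone is far slower than its base-mediated epimerisation.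

Compound list

1 | phloroglucinol | Oc1cc(O)cc(O)c1 | starting material
2 | butanoic acid | CCCC(=O)O | starting material
3 | 1-(2,4,6-trihydroxyphenyl)butan-1-one | CCCC(=O)c1c(O)cc(O)cc1O | intermediate
4 | 1-[2,4-bis(benzyloxy)-6-hydroxyphenyl]butan-1-one | CCCC(=O)c1c(O)cc(OCc2ccccc2)cc1OCc1ccccc1 | intermediate
5 | 3-chloro-3-methylbut-1-yne | CC(C)(Cl)C#C | starting material
6 | 1-{2,4-bis(benzyloxy)-6-[(2-methylbut-3-yn-2-yl)oxy]phenyl}butan-1-one | CCCC(=O)c1c(OC(C)(C)C#C)cc(OCc2ccccc2)cc1OCc1ccccc1 | intermediate
7 | 1-[4,6-bis(benzyloxy)-2-hydroxy-3-(3-methylbuta-1,2-dien-1-yl)phenyl]butan-1-one (not isolated) | CCCC(=O)c1c(O)c(C=C=C(C)C)c(OCc2ccccc2)cc1OCc1ccccc1 | intermediate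
8 | 1-[5,7-bis(benzyloxy)-2,2-dimethyl-2H-chromen-8-yl]butan-1-one | CCCC(=O)c1c(OCc2ccccc2)cc(OCc2ccccc2)c2c1OC(C)(C)C=C2 | intermediate
9 | 1-(5,7-dihydroxy-2,2-dimethylchroman-8-yl)butan-1-one | CCCC(=O)c1c(O)cc(O)c2c1OC(C)(C)CC2 | intermediate
10 | 6-methylheptanal | CC(C)CCCCC=O | starting material
11 | 1-[5,7-dihydroxy-6-(1-hydroxy-6-methylheptyl)-2,2-dimethylchroman-8-yl]butan-1-one (racemic, not isolated) | CCCC(=O)c1c(O)c(C(O)CCCCC(C)C)c(O)c2c1OC(C)(C)CC2 | intermediate
12 | 1,1′-[(6-methylheptane-1,1-diyl)bis(5,7-dihydroxy-2,2-dimethylchromane-6,8-diyl)]bis(butan-1-one) | CCCC(=O)c1c(O)c(C(CCCCC(C)C)c2c(O)c3c(c(C(=O)CCC)c2O)OC(C)(C)CC3)c(O)c2c1OC(C)(C)CC2 | intermediate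
13 | tetrakis(methoxymethyl) ether of 12 | CCCC(=O)c1c(OCOC)c(C(CCCCC(C)C)c2c(OCOC)c3c(c(C(=O)CCC)c2OCOC)OC(C)(C)CC3)c(OCOC)c2c1OC(C)(C)CC2 | intermediate
14 | bis-lithium (Z,Z)-enolate of 13 (not isolated) | CC/C=C(\O[Li])c1c(OCOC)c(C(CCCCC(C)C)c2c(OCOC)c3c(c(/C(O[Li])=C/CC)c2OCOC)OC(C)(C)CC3)c(OCOC)c2c1OC(C)(C)CC2 | intermediate
15 | bis[(Z)-trimethylsilyl enol ether] of 13 | CC/C=C(\O[Si](C)(C)C)c1c(OCOC)c(C(CCCCC(C)C)c2c(OCOC)c3c(c(/C(O[Si](C)(C)C)=C/CC)c2OCOC)OC(C)(C)CC3)c(OCOC)c2c1OC(C)(C)CC2 | intermediate
16 | diiodomethane | ICI | starting material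
17 | bis[(1R,2S)-2-ethyl-1-(trimethylsilyloxy)cyclopropyl] tetrakis(MOM) bridged bis-chroman | CC[C@H]1C[C@]1(O[Si](C)(C)C)c1c(OCOC)c(C(CCCCC(C)C)c2c(OCOC)c3c(c([C@@]4(O[Si](C)(C)C)C[C@@H]4CC)c2OCOC)OC(C)(C)CC3)c(OCOC)c2c1OC(C)(C)CC2 | intermediate
18 | bis[(1R,2S)-2-ethyl-1-hydroxycyclopropyl] tetrakis(MOM) bridged bis-chroman (not isolated) | CC[C@H]1C[C@]1(O)c1c(OCOC)c(C(CCCCC(C)C)c2c(OCOC)c3c(c([C@@]4(O)C[C@@H]4CC)c2OCOC)OC(C)(C)CC3)c(OCOC)c2c1OC(C)(C)CC2 | intermediate
19 | tetrakis(MOM) ether of the target, (2R,2′R) (not isolated) | CC[C@@H](C)C(=O)c1c(OCOC)c(C(CCCCC(C)C)c2c(OCOC)c3c(c(C(=O)[C@H](C)CC)c2OCOC)OC(C)(C)CC3)c(OCOC)c2c1OC(C)(C)CC2 | intermediate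
20 | (2R,2′R)-1,1′-[(6-methylheptane-1,1-diyl)bis(5,7-dihydroxy-2,2-dimethylchromane-6,8-diyl)]bis(2-methylbutan-1-one), CNP0324275.1 | CC[C@@H](C)C(=O)c1c(O)c(C(CCCCC(C)C)c2c(O)c3c(c(C(=O)[C@H](C)CC)c2O)OC(C)(C)CC3)c(O)c2c1OC(C)(C)CC2 | target

Total step count: 10. Longest linear sequence: 10 steps (1 → 20).

Steps most likely to fail

Step 9 (labelled step). Three things may go wrong.
- The bulky ligand-bound carbenoid may fail to reach alkenes that are shielded on both faces by the ortho oxygens.
- Unligated carbenoid recruited by the MOM oxygens may take over and erode facial selectivity.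
- ZnI2 may strip silyl or MOM groups, or trigger attack of the enol ether on an activated MOM acetal.

The fallback uses known chemistry and takes the stereocentre from the chiral pool. It sets out from 1 and comes back at 20. Commercial (R)-2-methylbutanoic acid is converted with (COCl)2 and catalytic DMF into (R)-2-methylbutanoyl chloride F1. This acylates 1 under mild Friedel–Crafts conditions (AlCl3, CH2Cl2–PhNO2, rt) to (R)-2-methyl-1-(2,4,6-trihydroxyphenyl)butan-1-one F2. The operations of steps 2 to 5 then give in turn the dibenzyl ether F3, the 1,1-dimethylpropargyl ether F4, the chromene F5 and (R)-1-(5,7-dihydroxy-2,2-dimethylchroman-8-yl)-2-methylbutan-1-one F6. Condensation of two molecules of F6 with 10 under the conditions of step 6 gives 20 directly, without MOM groups, enol ethers or cyclopropanes.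

Step 8. The deprotonation may give incomplete (Z) selectivity, since the twisted arene offers little steric differentiation, and the enol ethers may hydrolyse on isolation. Every (E)-alkene would map onto the wrong α-configuration.

The fallback sets out from 13 and comes back at 15. Compound 13 is silylated without regard to geometry (LiN(i-Pr)2, Me3SiCl, THF, −78 °C) to the mixed-geometry bis(silyl enol ether) F7. Saegusa–Ito oxidation (Pd(OAc)2, MeCN, rt) converts all isomers into the single bis[(E)-but-2-enoyl] compound F8. Conjugate hydride addition with LiBH(s-Bu)3 (THF, −78 °C) then acts on the s-cis enone, the conformer enforced by the large aryl group. This generates 14 with oxygen and ethyl cis by construction, and Me3SiCl gives 15.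

Step 10. Protonation may compete at the ethyl-bearing ring carbon, which cleaves C1–C2 and leads to an unbranched chain. Slow acid-catalysed epimerisation, or solvolysis of the diarylmethine bridge during prolonged MOM cleavage, is also possible.

The fallback sets out from 17 and comes back at 19. The silyl ethers are removed with K2CO3 in MeOH at 0 °C and 18 is isolated. Ring opening is then switched from electrophilic to carbanionic control with catalytic NaOMe in MeOH–THF at 0 °C. The cyclopropoxide expels the more stable primary homoenolate carbanion, so only CH2–C1 can break. An AcOH quench at full conversion limits enolisation, and 19 is isolated and purified. It is then carried through the second, acidic stage of step 10 with a short, separately tuned contact time.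

Further compounds

F1 | step 9 | (R)-2-methylbutanoyl chloride | CC[C@@H](C)C(=O)Cl
F2 | step 9 | (R)-2-methyl-1-(2,4,6-trihydroxyphenyl)butan-1-one | CC[C@@H](C)C(=O)c1c(O)cc(O)cc1O
F3 | step 9 | (R)-1-[2,4-bis(benzyloxy)-6-hydroxyphenyl]-2-methylbutan-1-one | CC[C@@H](C)C(=O)c1c(O)cc(OCc2ccccc2)cc1OCc1ccccc1
F4 | step 9 | (R)-1-{2,4-bis(benzyloxy)-6-[(2-methylbut-3-yn-2-yl)oxy]phenyl}-2-methylbutan-1-one | CC[C@@H](C)C(=O)c1c(OC(C)(C)C#C)cc(OCc2ccccc2)cc1OCc1ccccc1
F5 | step 9 | (R)-1-[5,7-bis(benzyloxy)-2,2-dimethyl-2H-chromen-8-yl]-2-methylbutan-1-one | CC[C@@H](C)C(=O)c1c(OCc2ccccc2)cc(OCc2ccccc2)c2c1OC(C)(C)C=C2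
F6 | step 9 | (R)-1-(5,7-dihydroxy-2,2-dimethylchroman-8-yl)-2-methylbutan-1-one | CC[C@@H](C)C(=O)c1c(O)cc(O)c2c1OC(C)(C)CC2
F7 | step 8 | bis(trimethylsilyl enol ether) of 13 as a mixture of alkene geometries | CCC=C(O[Si](C)(C)C)c1c(OCOC)c(C(CCCCC(C)C)c2c(OCOC)c3c(c(C(O[Si](C)(C)C)=CCC)c2OCOC)OC(C)(C)CC3)c(OCOC)c2c1OC(C)(C)CC2
F8 | step 8 | tetrakis(MOM) bridged bis-chroman bearing (E)-but-2-enoyl groups at C8 and C8′ | C/C=C/C(=O)c1c(OCOC)c(C(CCCCC(C)C)c2c(OCOC)c3c(c(C(=O)/C=C/C)c2OCOC)OC(C)(C)CC3)c(OCOC)c2c1OC(C)(C)CC2
F0 | step 10 | none | none
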